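## The problem

Target 21, 1-[4-hydroxy-3-(2-hydroxybenzyl)-2-methoxyphenyl]-3-phenylpropan-1-one, is a dihydrochalcone whose ring A is substituted on four adjacent carbons. C1' carries the 3-phenylpropanoyl chain, C2' a methoxy group, C3' the 2-hydroxybenzyl group (ring C) and C4' a free hydroxyl; C5' and C6' are CH. There is no stereocenter, so every selectivity question is one of regiochemistry and chemoselectivity. The benzyl carbon must sit between two oxygens, a position that direct C-benzylation of a resorcinol reaches only in competition with the other activated positions and with over-alkylation. The two ring A oxygens must also be told apart in the unfavourable sense: in a 2,4-dihydroxyaryl ketone the C2' hydroxyl is hydrogen-bonded to the carbonyl and is the less reactive one, yet it is the one that carries the methyl group. Sensitive features are the doubly benzylic methylene (acidic, so aryl metalation near it is unsafe), the enolizable and reducible aryl ketone, the methyl ether ortho to the carbonyl (cleaved by boron and aluminium halides) and two electron-rich phenols. The enabling feature is that C3' is flanked by the oxygenated carbons C2' and C4' while C5' and C6' are unsubstituted. This 2-alkylresorcinol unit is what an ynol ether (C3', C4' and the C4' oxygen) and the parent vinylketene (C2' with its oxygen, C1', C6', C5') assemble, and the two oxygens come from different reagents, so they are differentiated from the start.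

## Retrosynthesis

**21 from 20 from 19.** Only oxygen–protecting-group bonds are cut: the benzyl–oxygen bond on ring C and the silicon–oxygen bond at C4'. Two different masks are preferred to one global deprotection. The C4' silyl ether is created in the ring-forming step, whereas the ring C oxygen must pass through organolithium chemistry, where a benzyl ether is inert and an ortho-silyloxy group could migrate to a benzylic carbanion. The price is one extra step. The forward reactions must spare an aryl ketone and a methyl ether, which fluoride and hydrogen over palladium both do.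

**19 from 18 from 15 and 16.** The bond between the carbonyl carbon and its α-methylene is cut. Alcohol 18 comes from aldehyde 15 and the Grignard reagent 17 made from bromide 16, and oxidation gives ketone 19. The neighbouring cut, the aryl–carbonyl bond by Friedel–Crafts or Fries chemistry, would need Lewis acids that strip benzyl and silyl ethers and would have to choose between C1' and C5'. The precursor is smaller by ring B and eight carbons. The forward steps are a carbonyl addition and an oxidation that must leave the diarylmethane CH2 alone.

**15 from 14 from 13.** The O–CH3 bond at C2' and the C1'–CHO bond are cut, in that order. The free C2' hydroxyl of phenol 13 first serves as the directing group for formylation and is methylated afterwards. Its only free ortho carbon is C1', so a magnesium-mediated ortho-formylation has one possible site. Electrophilic formylation of the methyl ether would instead divide between C1' and C5'. Phenol 13 carries only the benzyl group and two unlike oxygens.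

**13 from 5 and 8.** This is the key cut: C2'–C3' and C4'–C5' (formally also C1'–C2', which is broken and re-made). Benzylation of a 2-metalated resorcinol diether would make the same C3' pattern but leave two equivalent oxygens to desymmetrize. The benzannulation delivers one as a free phenol and the other as a silyl ether. Phenol 13, with 29 carbons, falls into the acyclic siloxyalkyne 5 and the four-carbon enone 8. The forward reaction needs a regioselective ketene–alkyne cycloaddition and an alkyne nucleophilic enough to capture vinylketene 9 before it oligomerizes.

**5 from 2 from 1.** Both bonds to the benzyl-bearing alkyne carbon are cut: that carbon is inserted between the ester carbonyl carbon and the arylmethyl group of ester 2 by a homologation stopped at ynolate 4, which is silylated on oxygen. The neighbouring route, oxidation of a terminal acetylide, would first require an isomerization-prone 3-arylpropyne. Ester 2 is the benzyl ether of the commercial phenol ester 1.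

**8 from 7 from 6.** The enone double bond comes from loss of HBr from bromoketone 7, and the C–Br bond comes from the carboxyl group of acid 6. Both steps are simple, but 8 is volatile and polymerizes, so it is made immediately before use.

## Roads not taken

**Alternative 1: aldol folding of a pyranone-masked polyketide.**
- **Cut:** the C1'–C6' bond of ring A.
- **Forward step:** aqueous KOH would add to the unsubstituted ring carbon of 3-[2-(benzyloxy)benzyl]-2-(2-oxo-4-phenylbutyl)-4H-pyran-4-one A1. The ring opens to a formyl triketone enolate, the C1' methylene between two ketones condenses with the formyl carbon C6', and dehydration with enolization gives 1-{3-[2-(benzyloxy)benzyl]-2,4-dihydroxyphenyl}-3-phenylpropan-1-one A2.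
- **Merits:** the acyl chain is in place when the ring forms, the reagents are cheap, and no strained or volatile partner is needed. In this respect it is better than the chosen plan, which spends steps 6, 8 and 9 on the chain.
- **Weak points:** A2 has both ring A hydroxyls free, and the methyl group must go on the chelated C2' hydroxyl, against the innate preference for C4'. Protection of C4', methylation and deprotection add three steps before debenzylation. Under hydroxide the β-ketoaldehyde end can be lost by retro-Claisen cleavage, and the chain can fold the other way (C5' onto the side-chain ketone) to an isomeric ring. A1 itself needs a regiocontrolled pyranone synthesis.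
- **Comparison:** the chosen plan sets against the shorter chain installation the fact that 13 has its two oxygens already differentiated and only one position open to formylation.

**Alternative 2: tethered acyl transfer and ring closure of a diarylheptanoid dione.**
- **Cut:** the C3'–C4' and C1'–C6' bonds.
- **Forward step:** the dianion of 2-(3,5-dioxo-7-phenylheptyl)phenyl (2E)-3-ethoxyprop-2-enoate A3 would take the acyl group from the ring C oxygen onto C3'. C1' then adds to C6' with loss of ethoxide, closing and aromatizing ring A to 1-[2,4-dihydroxy-3-(2-hydroxybenzyl)phenyl]-3-phenylpropan-1-one A4.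
- **Merits:** no protecting groups up to the ring-forming event, the tether places the benzyl carbon at C3' by construction, and it is the shortest path to the carbon skeleton. It is clearly better than the chosen plan in step and atom economy up to that point.
- **Weak points:** A4 has three free phenols and the target needs methylation of the least reactive one, so protecting-group steps return and carry their own selectivity problem between the C4' and ring C hydroxyls. The two terminal α-methylenes of the dione are nearly equivalent, so the second deprotonation is not regioselective. The carbanion can add in conjugate fashion to the ethoxyacrylate instead of attacking the ester carbonyl. The aryl ester is open to cleavage by the ethoxide set free.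
- **Comparison:** the chosen plan sets against the brevity a cascade in which every intermediate belongs to a known class, and a product that needs no late oxygen differentiation.

**Alternative 3: Diels–Alder assembly from a Brassard-type diene and an ynone.**
- **Cut:** the C1'–C2' and C5'–C6' bonds.
- **Forward step:** 1,1-dimethoxy-2-[2-(benzyloxy)benzyl]-3-(trimethylsiloxy)buta-1,3-diene A5 and 5-phenylpent-1-yn-3-one A6 would combine in a Diels–Alder reaction. Loss of methanol and of the silyl group gives 1-{3-[2-(benzyloxy)benzyl]-4-hydroxy-2-methoxyphenyl}-3-phenylpropan-1-one A7.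
- **Merits:** A7 is the same compound as 20 of the chosen route, one hydrogenolysis from the target. The orientation rule puts the acyl group next to the retained methoxy group, and the methoxy/hydroxyl differentiation is built in. After ring formation this road is five steps shorter than the chosen one (steps 6 to 10) and is the most convergent of all.
- **Weak points:** A5 is a fully substituted, hydrolytically fragile ketene acetal with a bulky aralkyl group on an internal diene carbon. Its preparation is longer and less secure than that of the unsubstituted parent dienes. Strain in its s-cis conformer should slow the cycloaddition, and stepwise Mukaiyama–Michael addition to open-chain products or [2+2] addition may take over. The terminal ynone A6 is prone to polymerization.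
- **Comparison:** the chosen plan sets against its longer endgame two precursors that are each made in two steps by established reactions, and a ring-forming step whose regiochemistry does not depend on the conformation of a crowded diene.

Key step: step 5

Assumption: methyl 2-(2-hydroxyphenyl)acetate 1, 3-oxocyclobutane-1-carboxylic acid 6 and (2-bromoethyl)benzene 16 are taken as catalogue compounds.

## Route

Step 1
Reactants: 1 methyl 2-(2-hydroxyphenyl)acetate
Product: 2 methyl 2-[2-(benzyloxy)phenyl]acetate
Conditions: BnBr, K2CO3, DMF, rt
Reagents that add atoms: benzyl bromide, BrCc1ccccc1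
Why: Williamson etherification of the phenoxide; carbonate is too weak to enolize the arylacetate, so O-benzylation should outrun C-alkylation and lactonization.

Step 2
Reactants: 2 methyl 2-[2-(benzyloxy)phenyl]acetate
Product: 5 {[3-(2-(benzyloxy)phenyl)prop-1-yn-1-yl]oxy}triisopropylsilane, via lithium dibromoenolate 3 (not isolated), via lithium ynolate 4 (not isolated)
Conditions: CH2Br2, lithium 2,2,6,6-tetramethylpiperidide, THF, −78 °C; LiN(SiMe3)2, then n-BuLi, −78 °C to rt; i-Pr3SiCl, −78 °C to rt
Reagents that add atoms: dibromomethane, BrCBr; chlorotriisopropylsilane, CC(C)[Si](Cl)(C(C)C)C(C)C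
Why: Kowalski ester homologation stopped at the ynolate: LiCHBr2 adds to the ester, enolate 3 undergoes bromine–lithium exchange and 1,2-shift of the arylmethyl group to ynolate 4, and the bulky chlorosilane silylates 4 on oxygen. Addition at −78 °C is expected to be faster than enolization of the arylacetate.

Step 3
Reactants: 6 3-oxocyclobutane-1-carboxylic acid
Product: 7 3-bromocyclobutan-1-one
Conditions: HgO, Br2, MgSO4, CH2Cl2, reflux
Reagents that add atoms: bromine, BrBr
Why: Hunsdiecker bromodecarboxylation in the Cristol–Firth form: the acyl hypobromite formed from the mercury carboxylate fragments to a cyclobutyl radical that abstracts bromine.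

Step 4
Reactants: 7 3-bromocyclobutan-1-one
Product: 8 cyclobut-2-en-1-one
Conditions: n-Bu3N, neat, rt, reduced pressure, distillate trapped at −78 °C
Reagents that add atoms: none
Why: E1cB dehydrobromination of a β-bromo ketone; the involatile amine and its salt stay behind while the volatile enone is collected cold and used at once, which limits polymerization.

Step 5
Reactants: 5 {[3-(2-(benzyloxy)phenyl)prop-1-yn-1-yl]oxy}triisopropylsilane, 8 cyclobut-2-en-1-one
Product: 13 2-[2-(benzyloxy)benzyl]-3-[(triisopropylsilyl)oxy]phenol, via vinylketene 9 (not isolated), via 4-vinylcyclobutenone 10 (not isolated), via dienylketene 11 (not isolated), via cyclohexadienone 12 (not isolated)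
Conditions: toluene, 80 °C, sealed tube; 8 (1.3 equiv) added in portions as a cold toluene solution
Reagents that add atoms: none
Why: This is a Danheiser benzannulation, and the closest known reaction type is this same pairing of a cyclobutenone with a trialkylsiloxyalkyne, which gives 2-substituted 3-siloxyphenols. Heating opens 8 by four-electron conrotatory electrocyclic cleavage to vinylketene 9, and the electron-rich alkyne 5 adds across the ketene C=C bond in a [2+2] cycloaddition to give 4-vinylcyclobutenone 10. A second, reversible four-electron opening gives dienylketene 11; only the isomer with the vinyl group cis to the ketene carbon can react further, so the equilibrium drains through it. Ring A, the only ring that persists, closes by thermal six-electron disrotatory electrocyclization of 11, which re-forms the C1'–C2' bond and gives cyclohexadienone 12; tautomerization then gives phenol 13. The net result is insertion of the two alkyne carbons between the carbonyl carbon and the α-carbon of 8, so the bonds newly made are C2'–C3' and C4'–C5'. No stereocenter survives: the vinyl-bearing ring carbon of 10 forms as a racemate and becomes sp2 in 11. The selectivity needed is the regiochemistry of the [2+2] event, secured by the polarization of the ynol silyl ether: its benzyl-bearing β-carbon is the nucleophilic end and bonds to the electrophilic ketene carbonyl carbon, which puts the benzyl carbon between the free hydroxyl (the later methoxy) and the siloxy group. The bulky triisopropylsilyl group should keep the ynol ether intact at 80 °C and stay on its oxygen, so the two oxygens of 13 emerge differentiated.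

Step 6
Reactants: 13 2-[2-(benzyloxy)benzyl]-3-[(triisopropylsilyl)oxy]phenol
Product: 14 3-[2-(benzyloxy)benzyl]-2-hydroxy-4-[(triisopropylsilyl)oxy]benzaldehyde
Conditions: MgCl2, Et3N, (CH2O)n, MeCN, reflux; then 1 M HCl
Reagents that add atoms: paraformaldehyde (as formaldehyde), C=O
Why: Casnati–Skattebøl ortho-formylation: the magnesium phenoxide delivers formaldehyde to the ortho carbon through a chelate, and the resulting benzylic alkoxide is oxidized by a second formaldehyde through hydride transfer. C1' is the only free ortho position of the phenol and is also para to the siloxy group.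

Step 7
Reactants: 14 3-[2-(benzyloxy)benzyl]-2-hydroxy-4-[(triisopropylsilyl)oxy]benzaldehyde
Product: 15 3-[2-(benzyloxy)benzyl]-2-methoxy-4-[(triisopropylsilyl)oxy]benzaldehyde
Conditions: MeI, K2CO3, acetone, 50 °C, sealed tube
Reagents that add atoms: iodomethane, CI
Why: Williamson methylation of the only free phenoxide; the anhydrous, weakly polar medium is chosen to spare the aryl silyl ether.

Step 8
Reactants: 15 3-[2-(benzyloxy)benzyl]-2-methoxy-4-[(triisopropylsilyl)oxy]benzaldehyde, 16 (2-bromoethyl)benzene
Product: 18 rac-1-{3-[2-(benzyloxy)benzyl]-2-methoxy-4-[(triisopropylsilyl)oxy]phenyl}-3-phenylpropan-1-ol, via phenethylmagnesium bromide 17 (not isolated)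
Conditions: Mg, THF, rt to 40 °C (16 to 17); then 15, THF, 0 °C; aq NH4Cl
Reagents that add atoms: none
Why: Grignard addition of a primary alkylmagnesium bromide to an aryl aldehyde, the only electrophile present. The new carbinol center forms as a racemate and is erased in step 9.

Step 9
Reactants: 18 rac-1-{3-[2-(benzyloxy)benzyl]-2-methoxy-4-[(triisopropylsilyl)oxy]phenyl}-3-phenylpropan-1-ol
Product: 19 1-{3-[2-(benzyloxy)benzyl]-2-methoxy-4-[(triisopropylsilyl)oxy]phenyl}-3-phenylpropan-1-one
Conditions: Dess–Martin periodinane, NaHCO3, CH2Cl2, rt
Reagents that add atoms: none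
Why: Dess–Martin oxidation of a secondary benzylic alcohol under buffered conditions; the ethers and the diarylmethane methylene are not attacked by this reagent.

Step 10
Reactants: 19 1-{3-[2-(benzyloxy)benzyl]-2-methoxy-4-[(triisopropylsilyl)oxy]phenyl}-3-phenylpropan-1-one
Product: 20 1-{3-[2-(benzyloxy)benzyl]-4-hydroxy-2-methoxyphenyl}-3-phenylpropan-1-one
Conditions: Bu4NF, AcOH, THF, 0 °C
Reagents that add atoms: none
Why: Fluoride cleavage of an aryl silyl ether, driven by the Si–F bond and by the good leaving ability of a phenoxide para to a ketone. Acetic acid buffers the medium so the enolizable ketone does not meet strong base.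

Step 11
Reactants: 20 1-{3-[2-(benzyloxy)benzyl]-4-hydroxy-2-methoxyphenyl}-3-phenylpropan-1-one
Product: 21 1-[4-hydroxy-3-(2-hydroxybenzyl)-2-methoxyphenyl]-3-phenylpropan-1-one
Conditions: H2 (1 atm), Pd/C (10 wt%), EtOAc, rt
Reagents that add atoms: none
Why: Hydrogenolysis of an aryl benzyl ether over palladium. The electron-rich aryl ketone, conjugated with the para hydroxyl, should be reduced much more slowly, and the diarylmethane is inert.

## Compound list

1 | methyl 2-(2-hydroxyphenyl)acetate | COC(=O)Cc1ccccc1O | starting material
2 | methyl 2-[2-(benzyloxy)phenyl]acetate | COC(=O)Cc1ccccc1OCc1ccccc1 | intermediate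
3 | lithium 3-[2-(benzyloxy)phenyl]-1,1-dibromoprop-1-en-2-olate | [Li+].[O-]C(Cc1ccccc1OCc1ccccc1)=C(Br)Br | intermediate (not isolated)
4 | lithium 3-[2-(benzyloxy)phenyl]prop-1-yn-1-olate | [Li+].[O-]C#CCc1ccccc1OCc1ccccc1 | intermediate (not isolated)
5 | {[3-(2-(benzyloxy)phenyl)prop-1-yn-1-yl]oxy}triisopropylsilane | CC(C)[Si](OC#CCc1ccccc1OCc1ccccc1)(C(C)C)C(C)C | intermediate
6 | 3-oxocyclobutane-1-carboxylic acid | OC(=O)C1CC(=O)C1 | starting material
7 | 3-bromocyclobutan-1-one | O=C1CC(Br)C1 | intermediate
8 | cyclobut-2-en-1-one | O=C1C=CC1 | intermediate
9 | buta-1,3-dien-1-one (vinylketene) | C=CC=C=O | intermediate (not isolated)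
10 | rac-2-[2-(benzyloxy)benzyl]-3-[(triisopropylsilyl)oxy]-4-vinylcyclobut-2-en-1-one | O=C1C(Cc2ccccc2OCc2ccccc2)=C(O[Si](C(C)C)(C(C)C)C(C)C)C1C=C | intermediate (not isolated)
11 | (3E)-2-[2-(benzyloxy)benzyl]-3-[(triisopropylsilyl)oxy]hexa-1,3,5-trien-1-one (vinyl group cis to the ketene carbon) | O=C=C(Cc1ccccc1OCc1ccccc1)/C(O[Si](C(C)C)(C(C)C)C(C)C)=C\C=C | intermediate (not isolated)
12 | 2-[2-(benzyloxy)benzyl]-3-[(triisopropylsilyl)oxy]cyclohexa-2,4-dien-1-one | O=C1CC=CC(O[Si](C(C)C)(C(C)C)C(C)C)=C1Cc1ccccc1OCc1ccccc1 | intermediate (not isolated)
13 | 2-[2-(benzyloxy)benzyl]-3-[(triisopropylsilyl)oxy]phenol | CC(C)[Si](Oc1cccc(O)c1Cc1ccccc1OCc1ccccc1)(C(C)C)C(C)C | intermediate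
14 | 3-[2-(benzyloxy)benzyl]-2-hydroxy-4-[(triisopropylsilyl)oxy]benzaldehyde | O=Cc1ccc(O[Si](C(C)C)(C(C)C)C(C)C)c(Cc2ccccc2OCc2ccccc2)c1O | intermediate
15 | 3-[2-(benzyloxy)benzyl]-2-methoxy-4-[(triisopropylsilyl)oxy]benzaldehyde | COc1c(C=O)ccc(O[Si](C(C)C)(C(C)C)C(C)C)c1Cc1ccccc1OCc1ccccc1 | intermediate
16 | (2-bromoethyl)benzene | BrCCc1ccccc1 | starting material
17 | (2-phenylethyl)magnesium bromide | Br[Mg]CCc1ccccc1 | intermediate (not isolated)
18 | rac-1-{3-[2-(benzyloxy)benzyl]-2-methoxy-4-[(triisopropylsilyl)oxy]phenyl}-3-phenylpropan-1-ol | COc1c(C(O)CCc2ccccc2)ccc(O[Si](C(C)C)(C(C)C)C(C)C)c1Cc1ccccc1OCc1ccccc1 | intermediate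
19 | 1-{3-[2-(benzyloxy)benzyl]-2-methoxy-4-[(triisopropylsilyl)oxy]phenyl}-3-phenylpropan-1-one | COc1c(C(=O)CCc2ccccc2)ccc(O[Si](C(C)C)(C(C)C)C(C)C)c1Cc1ccccc1OCc1ccccc1 | intermediate
20 | 1-{3-[2-(benzyloxy)benzyl]-4-hydroxy-2-methoxyphenyl}-3-phenylpropan-1-one | COc1c(C(=O)CCc2ccccc2)ccc(O)c1Cc1ccccc1OCc1ccccc1 | intermediate
21 | 1-[4-hydroxy-3-(2-hydroxybenzyl)-2-methoxyphenyl]-3-phenylpropan-1-one | COc1c(C(=O)CCc2ccccc2)ccc(O)c1Cc1ccccc1O | target

## Step count and risks

Total step count: 11. Longest linear sequence: 9 steps (1, 2, 5, 6, 7, 8, 9, 10, 11); the two-step cyclobutenone branch (3, 4) joins at step 5.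

**Step 5 (key step).** The strained enone 8 or ketene 9 may oligomerize before capture. The new phenol may be O-acylated by ketene that has not found an alkyne. The ynol ether may be protodesilylated by adventitious acid. The parent cyclobutenone is the least substituted and least robust member of its class.
Fallback: setting out from siloxyalkyne 5, vinylketene 9 would be generated at room temperature by photochemical Wolff rearrangement instead of from 8. But-3-en-2-one F1 (purchased) would be trifluoroacetylated through its lithium enolate (LiN(SiMe3)2, CF3CO2CH2CF3, THF, −78 °C) to 1,1,1-trifluorohex-5-ene-2,4-dione F2. Diazo transfer with loss of the trifluoroacetyl group (MsN3, Et3N, MeCN, H2O) would give 1-diazobut-3-en-2-one F3. Irradiation of F3 with 5 (mercury lamp, Pyrex, CH2Cl2, rt) should give 9 and then 10, and brief heating at 80 °C would complete the passage through 11 and 12 to phenol 13, where the route is rejoined.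

**Step 2.** The carbenoid or residual amide base may deprotonate the benzylic α-position of the arylacetate instead of adding to the ester, returning ester or giving Claisen condensation. The ynolate may also be silylated on carbon.
Fallback: setting out from ester 2, reduction (i-Bu2AlH, CH2Cl2, −78 °C) would give 2-[2-(benzyloxy)phenyl]acetaldehyde F4. Corey–Fuchs olefination (CBr4, PPh3, CH2Cl2, 0 °C) would give 1-(benzyloxy)-2-(3,3-dibromoprop-2-en-1-yl)benzene F5. Treatment with n-BuLi (2 equiv, THF, −78 °C) would give lithium 3-[2-(benzyloxy)phenyl]prop-1-yn-1-ide F6. F6 would be oxidized in the same flask with LiOOt-Bu (from t-BuOOH and LiN(SiMe3)2) to ynolate 4, which is silylated as in step 2 to give 5.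

**Step 7.** The silyl group may be lost from the C4' oxygen, which is para to the formyl group and therefore a good leaving phenoxide, and the wrong oxygen then methylated. Alkylation of the chelated, flanked C2' hydroxyl may also be slow.
Fallback: setting out from aldehyde 14, the silyl group would be removed on purpose (Bu4NF, THF, 0 °C) to give 3-[2-(benzyloxy)benzyl]-2,4-dihydroxybenzaldehyde F7. Its non-chelated, more acidic C4' hydroxyl would be benzylated selectively (BnBr, KHCO3, DMF, rt) to 4-(benzyloxy)-3-[2-(benzyloxy)benzyl]-2-hydroxybenzaldehyde F8. Forcing methylation (MeI, K2CO3, DMF, 50 °C) would give 4-(benzyloxy)-3-[2-(benzyloxy)benzyl]-2-methoxybenzaldehyde F9. Addition of Grignard reagent 17 would give rac-1-{4-(benzyloxy)-3-[2-(benzyloxy)benzyl]-2-methoxyphenyl}-3-phenylpropan-1-ol F10, and Dess–Martin oxidation would give 1-{4-(benzyloxy)-3-[2-(benzyloxy)benzyl]-2-methoxyphenyl}-3-phenylpropan-1-one F11. One hydrogenolysis (H2, Pd/C, EtOAc) would remove both benzyl groups and rejoin the route at target 21, one step longer than the main line.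

**Step 11.** The aryl ketone may be over-reduced to the carbinol or the methylene compound, or hydrogenolysis may stall if ammonium residues from step 10 poison the catalyst.
Fallback: setting out from 20, the benzyl group would be removed without hydrogen by Lewis-acid-mediated benzyl transfer to a cation scavenger (BCl3, pentamethylbenzene, CH2Cl2, −78 °C), arriving at 21. The temperature is held at −78 °C because chelation-assisted cleavage of the C2' methyl ether by boron halides sets in on warming; this is the weak point of the fallback.

## Further compounds

F1 | step 5 | but-3-en-2-one (purchased) | CC(=O)C=C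
F2 | step 5 | 1,1,1-trifluorohex-5-ene-2,4-dione | C=CC(=O)CC(=O)C(F)(F)F
F3 | step 5 | 1-diazobut-3-en-2-one | C=CC(=O)C=[N+]=[N-]
F4 | step 2 | 2-[2-(benzyloxy)phenyl]acetaldehyde | O=CCc1ccccc1OCc1ccccc1
F5 | step 2 | 1-(benzyloxy)-2-(3,3-dibromoprop-2-en-1-yl)benzene | BrC(Br)=CCc1ccccc1OCc1ccccc1
F6 | step 2 | lithium 3-[2-(benzyloxy)phenyl]prop-1-yn-1-ide | [Li+].[C-]#CCc1ccccc1OCc1ccccc1
F7 | step 7 | 3-[2-(benzyloxy)benzyl]-2,4-dihydroxybenzaldehyde | O=Cc1ccc(O)c(Cc2ccccc2OCc2ccccc2)c1O
F8 | step 7 | 4-(benzyloxy)-3-[2-(benzyloxy)benzyl]-2-hydroxybenzaldehyde | O=Cc1ccc(OCc2ccccc2)c(Cc2ccccc2OCc2ccccc2)c1O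
F9 | step 7 | 4-(benzyloxy)-3-[2-(benzyloxy)benzyl]-2-methoxybenzaldehyde | COc1c(C=O)ccc(OCc2ccccc2)c1Cc1ccccc1OCc1ccccc1
F10 | step 7 | rac-1-{4-(benzyloxy)-3-[2-(benzyloxy)benzyl]-2-methoxyphenyl}-3-phenylpropan-1-ol | COc1c(C(O)CCc2ccccc2)ccc(OCc2ccccc2)c1Cc1ccccc1OCc1ccccc1
F11 | step 7 | 1-{4-(benzyloxy)-3-[2-(benzyloxy)benzyl]-2-methoxyphenyl}-3-phenylpropan-1-one | COc1c(C(=O)CCc2ccccc2)ccc(OCc2ccccc2)c1Cc1ccccc1OCc1ccccc1
F0 | step 11 | none | none
A1 | alternative 1 | 3-[2-(benzyloxy)benzyl]-2-(2-oxo-4-phenylbutyl)-4H-pyran-4-one | O=C(CCc1ccccc1)Cc1occc(=O)c1Cc1ccccc1OCc1ccccc1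
A2 | alternative 1 | 1-{3-[2-(benzyloxy)benzyl]-2,4-dihydroxyphenyl}-3-phenylpropan-1-one | O=C(CCc1ccccc1)c1ccc(O)c(Cc2ccccc2OCc2ccccc2)c1O
A3 | alternative 2 | 2-(3,5-dioxo-7-phenylheptyl)phenyl (2E)-3-ethoxyprop-2-enoate | CCO/C=C/C(=O)Oc1ccccc1CCC(=O)CC(=O)CCc1ccccc1
A4 | alternative 2 | 1-[2,4-dihydroxy-3-(2-hydroxybenzyl)phenyl]-3-phenylpropan-1-one | O=C(CCc1ccccc1)c1ccc(O)c(Cc2ccccc2O)c1O
A5 | alternative 3 | 1,1-dimethoxy-2-[2-(benzyloxy)benzyl]-3-(trimethylsiloxy)buta-1,3-diene | COC(OC)=C(Cc1ccccc1OCc1ccccc1)C(=C)O[Si](C)(C)C
A6 | alternative 3 | 5-phenylpent-1-yn-3-one | C#CC(=O)CCc1ccccc1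
A7 | alternative 3 | 1-{3-[2-(benzyloxy)benzyl]-4-hydroxy-2-methoxyphenyl}-3-phenylpropan-1-one | COc1c(C(=O)CCc2ccccc2)ccc(O)c1Cc1ccccc1OCc1ccccc1
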